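**The choice.** Decide first to set product against substrate lost, not against time: dividing one rate by the other removes the clock.

all flasks: free catalyst 7.1 mol%
- south: substrate 40 mM; partner 1.1 equiv; run made earlier
- flask: substrate 20 mM; partner 1.10 equiv

south run (percent of the substrate charged)

| time / h | product / % | substrate / % |
|---|---|---|
| 2.50 | 14 | 38 |
| 6.00 | 19 | 18 |
| 12.0 | 28 | 3 |
| 20.0 | 33 | 2 |

(readings scatter by 2 percentage points)

- no earlier run changes the charge of free catalyst; that part of a forecast is a guess
- no earlier run changes the charge of partner; that part of a forecast is a guess

- factor on the rate of making product when 20% of the substrate are converted if partner is charged twice over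
- factor on the rate when 20% of the substrate are converted if free catalyst is charged at 1.5 mol% instead

**South's balance.** The last south reading, at 20.0 h, has substrate at 2% and product at 33%, so 65 percentage points of the charge is missing from both peaks. Catalyst was charged at 7.1 mol%, less than that gap, so I read the missing substrate as taken by a rival route. The product share over that missing share is what you carry: the end odds, a selectivity factor, 0.508 as read in south.

**The neighbour.** This flask has the same mol% as south, so [substrate] and [free catalyst] as charged are both lower by a factor of 2.00. I assume that the rival takes two substrate, going with [substrate] squared, while the product route goes with [substrate] and with [free catalyst] to an order n. The odds then follow [free catalyst] to the n over [substrate]. At order 1 this flask keeps south's odds and ends near 33.7% product. At order 0.5 the odds become 0.718, and product ends near 41.8%.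

**My commitment.** The same two orders bracket the catalyst factor between 0.211 and 0.460; on partner the odds give me no figure.

**The forecast.** The forecast, which names a centre where I keep a bracket, gives 1.3 (1 to 2.1) for partner and 0.22 (0.08 to 0.5) for catalyst, saying “Taking first order, 1.5/7.1 gives about 0.21”.

**The result.**

    catalyst intermediate A → catalyst intermediate B (k = 2.77 h⁻¹)
    2 catalyst intermediate B ⇌ resting dimer, settled at all times (K = 390 L mol⁻¹)
    partner + free catalyst → catalyst intermediate A (k = 122 L mol⁻¹ h⁻¹)
    substrate + catalyst intermediate B → catalyst intermediate C (k = 117 L mol⁻¹ h⁻¹)
    2 substrate → homo dimer (k = 6.55 L mol⁻¹ h⁻¹)
    catalyst intermediate C → free catalyst + product (k = 3.54 h⁻¹)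

The flask gives 1.23 for doubled partner and 0.257 for the lower catalyst charge; the catalyst factor lies inside my bracket. After 2.50 d this flask holds product at 38.1% and homo dimer at 61.8% of the substrate charged, with substrate at 0.0955%. Its end odds are therefore 0.618, a factor of 1.22 over south's reading. Set against the dilution, that factor reads as an order n of 0.717 in catalyst.

The runs were generated by integration on assumed constants, noise included.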